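Abbreviations: geranyl = (2E)-3,7-dimethylocta-2,6-dienyl; MOM = methoxymethyl; TBS = tert-butyldimethylsilyl; TIPS = triisopropylsilyl.

## The problem

The target **21** is a (2S)-flavanone: ring C is a chroman-4-one fused to a phloroglucinol-type ring A and carries a 3-methoxy-4,5-dihydroxyphenyl ring B at C2. Ring A has free hydroxyls at C5 and C7 and an (E)-geranyl chain at C6, between the two hydroxyls and para to the ring oxygen O1. Sterically controlled alkylation or protection of acylphloroglucinols would be expected to lead to the C8 isomer, so the C6 placement has to be secured by design. C2 is the only stereocentre, so nothing in the molecule can relay to it and a catalyst must set it. It is a benzylic ether carbon β to the C4 ketone, and it is lost by retro-oxa-Michael opening to the 2′-hydroxychalcone whenever the C3 enolate forms. The two trisubstituted alkenes of the geranyl chain rule out strong protic or Lewis acids (cyclisation onto the flanking phenols), electrophilic halogen, most oxidants and hydrogenation, and with them benzyl ethers and Friedel–Crafts acylation. The five phenols therefore need groups that leave under mild acid. The key step rests on the C3–C4 bond of ring C. C3 is a methylene and C4 an aryl ketone carbon, so this bond is the saturated form of the C3=C4 double bond of a cyclic enol silane. Olefin metathesis can form that double bond from a vinyl group on C2 and the 1-siloxyvinyl form of an ortho-acetyl group, with no oxidation near the geranyl chain.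

## Retrosynthesis

**21 from 19.** No skeletal bond is cut. The ketone is masked as the 4-siloxy-2H-chromene **19** and the four phenols as MOM ethers. A single acidic methanolysis should hydrolyse the enol silane to the flavanone **20** and then remove the acetals. Acid is preferred to fluoride for the first event because it passes through C3 protonation, not through the flavanone enolate, which can open ring C and erode C2.

**19 from 18 (C3=C4).** The ring-C double bond is cut by ring-closing metathesis, giving the acyclic aryl ether **18** with a vinyl group on C2 and a 1-(TBS-oxy)vinyl group on ring A. The neighbouring cuts are weaker. Cutting O1–C2 leads to the oxa-Michael closure of a chalcone, which is reversible and racemising. Cutting C4–C4a needs a Friedel–Crafts acylation under acid. Cutting C2–C3 needs carbenoid or enolate chemistry next to an ether oxygen. Metathesis is neutral, releases only ethylene and leaves the C2–O bond untouched. The forward reaction must engage two terminal alkenes in the presence of two trisubstituted ones and must not migrate the allylic double bond.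

**18 from 16, and 16 from 10 and 15 (O1–C2).** The enol silane comes from methyl ketone **16** by enolisation and O-silylation. In **16** the branched allyl aryl ether bond is cut, leading to the phenol **10** and the linear cinnamyl carbonate **15**. An iridium-catalysed asymmetric allylic etherification forms this bond branch-selectively and sets C2 under ligand control. A Mitsunobu reaction of a 1-arylallyl alcohol would leak through SN2′ and ionisation pathways. This cut halves the molecule and makes the route convergent. The forward reaction needs the hindered, hydrogen-bonded ortho-acyl phenoxide to attack the substituted allyl terminus.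

**10 from 7 via 8 and 9 (C4a–acyl).** The acetyl group must sit ortho to the free hydroxyl (the future O1), with the geranyl chain para to that hydroxyl. Geranylation and sterically controlled protection of 2,4,6-trihydroxyacetophenone would be expected to leave free the hydroxyl next to the chain, the pattern of the 8-geranyl series. The acetyl group is therefore removed to give the symmetric phenol **7**, whose two ortho positions are equivalent. Friedel–Crafts acetylation would destroy the acetals and the chain. The forward sequence is a magnesium-mediated ortho-formylation to **8**, methyl Grignard addition to **9** and benzylic oxidation to **10**, all under basic or neutral conditions.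

**7 from 6, and 6 from 3 and 4 (C6–C1″).** The geranyl–arene bond is cut to the bromide **4** and the aryllithium **5**, which forms from the silyl ether **3** by lithiation between the two MOM-oxy groups. The mirror plane of **3** makes this the only doubly activated position, so the chain ends up para to the silyl-protected oxygen. **3** comes from phloroglucinol **1** through the mono-TIPS ether **2**. The TIPS group is chosen because it survives n-BuLi, directs lithiation poorly and is removed by fluoride, giving **7** from **6**.

**15 from 11.** The carbonate comes from the allylic alcohol **14**, made by reduction of the cinnamate **13**. **13** comes from aldehyde **12** by Horner–Wadsworth–Emmons olefination, and **12** from 5-hydroxyvanillin **11** by double MOM protection. The linear carbonate is preferred to a racemic branched one because the iridium catalyst gives its highest enantioselectivity from the linear isomer.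

## Roads not taken

**Alternative 1:** Ring A would be cut at C5–C6, C7–C8 and C4a–C5 and built by a photochemical Wolff benzannulation. Irradiation of the diazoketone A2, a (2S)-2-aryl-2,3-dihydropyran-4-one with a diazoacetyl group at C6, would give a vinylketene. This would combine with the geranyl-substituted siloxyalkyne A3 by [2+2] cycloaddition, four-electron ring opening and six-electron closure, giving the phenol A1.
- Merit: the alkyne substituents fix the geranyl chain at C6, the silyl ether at C7 and the free hydroxyl at C5 by construction. This is better than the chosen plan, which spends seven steps on the ring-A pattern.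
- Weak points: A2 needs an asymmetric hetero-Diels–Alder reaction and a diazo transfer on a base-sensitive β-alkoxy enone whose C2 centre can open by β-elimination. The photolysis acts on a cross-conjugated enone beside an electron-rich arene. The thermal stage of the benzannulation and the sensitive ynol silyl ether A3 add risk. The step count would be no lower.
- Comparison: the chosen plan sets against the regiochemical advantage a stereocentre made by a well-understood catalytic reaction and a ring closure with a close precedent.

**Alternative 2:** The C2–C3 bond would be cut. Rh2(PTTL)4, a chiral carboxylate of divalent rhodium used as the antipode giving the (2S) product, would convert the diazoketone A5 into a carbenoid that inserts into the benzylic O–CH2 bond, closing ring C and setting C2 in one step to give the flavanone A4.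
- Merit: if it worked it would be shorter than the chosen plan, since the benzyl ether needs neither a cinnamyl carbonate nor an iridium step, and ring and stereocentre would form together.
- Weak points: the carbenoid sits five atoms from the ether oxygen, so oxonium ylide formation and a [1,2]-shift of the benzyl group to close a five-membered ring would be expected to compete strongly with the six-membered C–H insertion. Cyclopropanation of the geranyl alkenes and attack on the electron-rich arenes are further drains. Enantiocontrol for this type of insertion is not established.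
- Comparison: the chosen plan is longer but separates the stereocentre from the ring closure, and each has a direct precedent.

**Alternative 3:** The O1–C8a bond would be cut. The C2 hydroxyl of the bromo diol A7 would couple with the aryl bromide under CuI, a phenanthroline ligand and Cs2CO3, giving the flavan-4-ol A6. Oxidation of the C4 carbinol would give **20**.
- Merit: the C2–O bond is never broken or made ionisable and C2 can come from a reliable asymmetric ketone reduction. In configurational security this road is better than the chosen one, whose allylic aryl ether can ionise.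
- Weak points: the bromide must sit para to the geranyl chain on a fully substituted, electron-rich ring. This brings back the regiochemical problem with a halogen that does not tolerate the lithiation used for the chain. Such a hindered bromide would need high temperature, where the 1,3-diol monoalkoxide can fragment by retro-aldol. C4 would have to be reduced and later re-oxidised.
- Comparison: the chosen plan offers a shorter path to ring C, no halogenated ring A and no redox detour.

Key step: step 14

Remark on the chemistry: the sense of induction in step 12 is assigned by analogy with 1-arylallyl ethers and amines made with this ligand family; if it proved opposite, the (Ra,R,R) ligand would be used with no other change.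

## Route

Step 1
Reactants: 1 phloroglucinol
Product: 2 5-(triisopropylsilyloxy)benzene-1,3-diol
Conditions: TIPSCl (1.0 equiv), imidazole, DMF, 0 °C to rt; 1 in threefold excess, removed by aqueous wash
Reagents that add atoms: triisopropylsilyl chloride, CC(C)[Si](Cl)(C(C)C)C(C)C
Why: Silylation of a phenol with a silyl chloride and imidazole; the excess of the cheap, water-soluble triol biases the statistical reaction toward the mono-ether. The TIPS group is chosen because it survives n-BuLi and is a poor directing group.

Step 2
Reactants: 2 5-(triisopropylsilyloxy)benzene-1,3-diol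
Product: 3 [3,5-bis(methoxymethoxy)phenoxy]triisopropylsilane
Conditions: MOMCl, i-Pr2NEt, CH2Cl2, 0 °C to rt
Reagents that add atoms: chloromethyl methyl ether, COCCl
Why: Standard acetalisation of the two remaining phenols under amine base, which leaves the aryl silyl ether intact. The product keeps its mirror plane, so no regiochemical question arises.

Step 3
Reactants: 3 [3,5-bis(methoxymethoxy)phenoxy]triisopropylsilane; 4 geranyl bromide
Product: 6 [4-geranyl-3,5-bis(methoxymethoxy)phenoxy]triisopropylsilane, via aryllithium 5 (not isolated)
Conditions: n-BuLi, THF, 0 °C; then CuI (10 mol%), 4, −78 °C to rt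
Reagents that add atoms: none
Why: Directed ortho-metalation: the position flanked by both MOM-oxy groups is lithiated selectively because two directing groups cooperate there and the hindered silyl ether directs weakly. Copper-catalysed coupling of the aryllithium with the primary allylic bromide should give the SN2 product with the E alkene retained.

Step 4
Reactants: 6 [4-geranyl-3,5-bis(methoxymethoxy)phenoxy]triisopropylsilane
Product: 7 4-geranyl-3,5-bis(methoxymethoxy)phenol
Conditions: Bu4NF, THF, 0 °C; aq NH4Cl
Reagents that add atoms: none
Why: Fluoride cleavage of an aryl silyl ether; acetals and alkenes are inert. The phenol obtained is symmetric with the chain para to the hydroxyl.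

Step 5
Reactants: 7 4-geranyl-3,5-bis(methoxymethoxy)phenol
Product: 8 3-geranyl-6-hydroxy-2,4-bis(methoxymethoxy)benzaldehyde
Conditions: MgCl2, Et3N, (CH2O)n, MeCN, reflux
Reagents that add atoms: paraformaldehyde (as formaldehyde), C=O
Why: Magnesium-mediated ortho-formylation of a phenol: the magnesium phenoxide adds to formaldehyde at the ortho carbon and a second formaldehyde accepts hydride. The two ortho positions are equivalent and the para position is blocked, so a single aldehyde should form; the basic medium spares the acetals and the chain.

Step 6
Reactants: 8 3-geranyl-6-hydroxy-2,4-bis(methoxymethoxy)benzaldehyde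
Product: 9 1-[3-geranyl-6-hydroxy-2,4-bis(methoxymethoxy)phenyl]ethanol (racemic)
Conditions: MeMgBr (3 equiv), THF, −78 to 0 °C; aq NH4Cl
Reagents that add atoms: methylmagnesium bromide, C[Mg]Br
Why: Grignard addition to an aldehyde; the first equivalent is consumed by the phenol. The new carbinol centre is racemic and is erased in the next step, for which the crude alcohol is used.

Step 7
Reactants: 9 1-[3-geranyl-6-hydroxy-2,4-bis(methoxymethoxy)phenyl]ethanol
Product: 10 1-[3-geranyl-6-hydroxy-2,4-bis(methoxymethoxy)phenyl]ethanone
Conditions: MnO2 (activated), CH2Cl2, rt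
Reagents that add atoms: none
Why: MnO2 oxidation of a benzylic alcohol to the aryl ketone, which does not touch trisubstituted alkenes. The intramolecular hydrogen bond of the ortho-hydroxy ketone makes the product the stable end point.

Step 8
Reactants: 11 5-hydroxyvanillin
Product: 12 3-methoxy-4,5-bis(methoxymethoxy)benzaldehyde
Conditions: MOMCl, i-Pr2NEt, CH2Cl2, 0 °C to rt
Reagents that add atoms: chloromethyl methyl ether, COCCl
Why: Acetalisation of both catechol hydroxyls under amine base; the aldehyde is unaffected.

Step 9
Reactants: 12 3-methoxy-4,5-bis(methoxymethoxy)benzaldehyde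
Product: 13 ethyl (2E)-3-[3-methoxy-4,5-bis(methoxymethoxy)phenyl]prop-2-enoate
Conditions: (EtO)2P(O)CH2CO2Et, NaH, THF, 0 °C to rt
Reagents that add atoms: triethyl phosphonoacetate, CCOC(=O)CP(=O)(OCC)OCC
Why: Horner–Wadsworth–Emmons olefination; the stabilised phosphonate anion gives the E cinnamate.

Step 10
Reactants: 13 ethyl (2E)-3-[3-methoxy-4,5-bis(methoxymethoxy)phenyl]prop-2-enoate
Product: 14 (2E)-3-[3-methoxy-4,5-bis(methoxymethoxy)phenyl]prop-2-en-1-ol
Conditions: i-Bu2AlH, CH2Cl2, −78 °C; aq potassium sodium tartrate
Reagents that add atoms: none
Why: 1,2-Reduction of an α,β-unsaturated ester to the allylic alcohol by the aluminium hydride at low temperature; the alkene geometry is retained.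

Step 11
Reactants: 14 (2E)-3-[3-methoxy-4,5-bis(methoxymethoxy)phenyl]prop-2-en-1-ol
Product: 15 tert-butyl (2E)-3-[3-methoxy-4,5-bis(methoxymethoxy)phenyl]prop-2-enyl carbonate
Conditions: Boc2O, Bu4NHSO4 (cat.), 30% aq NaOH, CH2Cl2, 0 °C to rt
Reagents that add atoms: di-tert-butyl dicarbonate, CC(C)(C)OC(=O)OC(=O)OC(C)(C)C
Why: Phase-transfer acylation of the primary allylic alcohol. The tert-butyl carbonate is chosen because the tert-butoxide it releases in step 12 is a base but not a competing nucleophile.

Step 12
Reactants: 10 1-[3-geranyl-6-hydroxy-2,4-bis(methoxymethoxy)phenyl]ethanone; 15 tert-butyl (2E)-3-[3-methoxy-4,5-bis(methoxymethoxy)phenyl]prop-2-enyl carbonate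
Product: 16 1-{3-geranyl-2,4-bis(methoxymethoxy)-6-[(1S)-1-(3-methoxy-4,5-bis(methoxymethoxy)phenyl)prop-2-enyloxy]phenyl}ethanone
Conditions: [Ir(cod)Cl]2 (2 mol%), (Sa,S,S)-binaphthyl-2,2′-diyl N,N-bis(1-phenylethyl)phosphoramidite (4 mol%), TBD (8 mol%), THF, rt to 40 °C
Reagents that add atoms: none
Why: Iridium-catalysed asymmetric allylic etherification: the cyclometalated iridium–phosphoramidite complex ionises the linear carbonate to a π-allyl complex, and the aryloxide (formed by the released tert-butoxide) attacks the aryl-substituted terminus anti to the metal to give the branched ether. The C2 stereocentre is set by the ligand, whose (Sa,S,S) enantiomer is expected to give the (S) ether. Electron-rich cinnamyl carbonates and ortho-substituted phenols lie within the known scope of this reaction.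

Step 13
Reactants: 16 1-{3-geranyl-2,4-bis(methoxymethoxy)-6-[(1S)-1-(3-methoxy-4,5-bis(methoxymethoxy)phenyl)prop-2-enyloxy]phenyl}ethanone
Product: 18 tert-butyl{1-[3-geranyl-2,4-bis(methoxymethoxy)-6-{[(1S)-1-(3-methoxy-4,5-bis(methoxymethoxy)phenyl)prop-2-enyl]oxy}phenyl]ethenyloxy}dimethylsilane, via potassium enolate 17 (not isolated)
Conditions: KN(SiMe3)2, THF, −78 °C; then TBSOTf, −78 °C; Et3N, cold aq NaHCO3
Reagents that add atoms: tert-butyldimethylsilyl triflate, CC(C)(C)[Si](C)(C)OS(=O)(=O)C(F)(F)F
Why: Kinetic deprotonation of the methyl ketone, by far the most acidic C–H, followed by O-silylation of the potassium enolate at −78 °C. The cold, non-acidic conditions protect the four acetals and the ionisable allylic ether, and with a small excess of base the C2–H is not touched.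

Step 14
Reactants: 18 tert-butyl{1-[3-geranyl-2,4-bis(methoxymethoxy)-6-{[(1S)-1-(3-methoxy-4,5-bis(methoxymethoxy)phenyl)prop-2-enyl]oxy}phenyl]ethenyloxy}dimethylsilane
Product: 19 tert-butyl{[(2S)-6-geranyl-5,7-bis(methoxymethoxy)-2-(3-methoxy-4,5-bis(methoxymethoxy)phenyl)-2H-chromen-4-yl]oxy}dimethylsilane
Conditions: second-generation Grubbs catalyst RuCl2(=CHPh)(PCy3)(H2IMes) (5–10 mol%), 1,4-benzoquinone (10 mol%), CH2Cl2 (0.005 M), 40 °C, dark, Ar purge
Reagents that add atoms: none
Why: The ruthenium benzylidene exchanges with the monosubstituted vinyl group to place the alkylidene on C3; intramolecular [2+2] cycloaddition with the 1-siloxyvinyl alkene gives a ruthenacyclobutane, and cycloreversion forms C3=C4 and releases the methylidene, which turns over with loss of ethylene. The closest known reactions are ring-closing metathesis of olefinic silyl enol ethers to cyclic enol silanes (including N-allyl 2-(1-siloxyvinyl)anilines to 4-siloxy-1,2-dihydroquinolines) and of ortho-vinylaryl allyl ethers to 2H-chromenes. Ring C closes as a six-membered ring with the new double bond endocyclic, driven by escape of ethylene. No stereocentre is formed; C2 is outside the metallacycle and its C–O and C–H bonds are not involved. The step needs the two terminal alkenes to react in preference to the geranyl alkenes, which is secured because trisubstituted alkenes are poor partners for this catalyst and could only close a large ring. High dilution suppresses dimerisation through the vinyl group, and benzoquinone suppresses migration of the allylic double bond by ruthenium hydrides. The mild temperature and exclusion of light guard against electrocyclic opening of the 2H-chromene, which would erode C2. The crude product is taken directly into step 15.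

Step 15
Reactants: 19 tert-butyl{[(2S)-6-geranyl-5,7-bis(methoxymethoxy)-2-(3-methoxy-4,5-bis(methoxymethoxy)phenyl)-2H-chromen-4-yl]oxy}dimethylsilane
Product: 21 (2S)-2-(3,4-dihydroxy-5-methoxyphenyl)-6-geranyl-5,7-dihydroxychroman-4-one, via flavanone tetrakis-MOM ether 20 (not isolated)
Conditions: HCl (about 1.5 M) in MeOH–THF, rt to 40 °C
Reagents that add atoms: none
Why: Acid solvolysis: protonation of the enol silane at C3 and transfer of the silyl group to methanol gives the ketone, and acetal exchange with methanol then removes the four MOM groups. Acid is used instead of fluoride so that the flavanone enolate, which can open ring C by β-elimination of the phenoxide, is never formed. The conditions are kept mild to spare the geranyl alkenes.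

## Compound list

1 | phloroglucinol (benzene-1,3,5-triol) | Oc1cc(O)cc(O)c1 | starting material
2 | 5-(triisopropylsilyloxy)benzene-1,3-diol | CC(C)[Si](Oc1cc(O)cc(O)c1)(C(C)C)C(C)C | intermediate
3 | [3,5-bis(methoxymethoxy)phenoxy]triisopropylsilane | COCOc1cc(OCOC)cc(O[Si](C(C)C)(C(C)C)C(C)C)c1 | intermediate
4 | geranyl bromide, (2E)-1-bromo-3,7-dimethylocta-2,6-diene | CC(C)=CCC/C(C)=C/CBr | starting material
5 | [2,6-bis(methoxymethoxy)-4-(triisopropylsilyloxy)phenyl]lithium | [Li]c1c(OCOC)cc(O[Si](C(C)C)(C(C)C)C(C)C)cc1OCOC | intermediate (not isolated)
6 | [4-geranyl-3,5-bis(methoxymethoxy)phenoxy]triisopropylsilane | COCOc1cc(O[Si](C(C)C)(C(C)C)C(C)C)cc(OCOC)c1C/C=C(\C)CCC=C(C)C | intermediate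
7 | 4-geranyl-3,5-bis(methoxymethoxy)phenol | COCOc1cc(O)cc(OCOC)c1C/C=C(\C)CCC=C(C)C | intermediate
8 | 3-geranyl-6-hydroxy-2,4-bis(methoxymethoxy)benzaldehyde | O=Cc1c(O)cc(OCOC)c(C/C=C(\C)CCC=C(C)C)c1OCOC | intermediate
9 | 1-[3-geranyl-6-hydroxy-2,4-bis(methoxymethoxy)phenyl]ethanol, racemic | CC(O)c1c(O)cc(OCOC)c(C/C=C(\C)CCC=C(C)C)c1OCOC | intermediate
10 | 1-[3-geranyl-6-hydroxy-2,4-bis(methoxymethoxy)phenyl]ethanone | CC(=O)c1c(O)cc(OCOC)c(C/C=C(\C)CCC=C(C)C)c1OCOC | intermediate
11 | 5-hydroxyvanillin (3,4-dihydroxy-5-methoxybenzaldehyde) | COc1cc(C=O)cc(O)c1O | starting material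
12 | 3-methoxy-4,5-bis(methoxymethoxy)benzaldehyde | COCOc1cc(C=O)cc(OC)c1OCOC | intermediate
13 | ethyl (2E)-3-[3-methoxy-4,5-bis(methoxymethoxy)phenyl]prop-2-enoate | CCOC(=O)/C=C/c1cc(OC)c(OCOC)c(OCOC)c1 | intermediate
14 | (2E)-3-[3-methoxy-4,5-bis(methoxymethoxy)phenyl]prop-2-en-1-ol | OC/C=C/c1cc(OC)c(OCOC)c(OCOC)c1 | intermediate
15 | tert-butyl (2E)-3-[3-methoxy-4,5-bis(methoxymethoxy)phenyl]prop-2-enyl carbonate | CC(C)(C)OC(=O)OC/C=C/c1cc(OC)c(OCOC)c(OCOC)c1 | intermediate
16 | 1-{3-geranyl-2,4-bis(methoxymethoxy)-6-[(1S)-1-(3-methoxy-4,5-bis(methoxymethoxy)phenyl)prop-2-enyloxy]phenyl}ethanone | C=C[C@H](Oc1cc(OCOC)c(C/C=C(\C)CCC=C(C)C)c(OCOC)c1C(C)=O)c1cc(OC)c(OCOC)c(OCOC)c1 | intermediate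
17 | potassium enolate of 16 (potassium 1-arylethenolate, S at the ether carbon) | C=C[C@H](Oc1cc(OCOC)c(C/C=C(\C)CCC=C(C)C)c(OCOC)c1C(=C)[O-])c1cc(OC)c(OCOC)c(OCOC)c1.[K+] | intermediate (not isolated)
18 | tert-butyl{1-[3-geranyl-2,4-bis(methoxymethoxy)-6-{[(1S)-1-(3-methoxy-4,5-bis(methoxymethoxy)phenyl)prop-2-enyl]oxy}phenyl]ethenyloxy}dimethylsilane | C=C[C@H](Oc1cc(OCOC)c(C/C=C(\C)CCC=C(C)C)c(OCOC)c1C(=C)O[Si](C)(C)C(C)(C)C)c1cc(OC)c(OCOC)c(OCOC)c1 | intermediate (precursor of the key step)
19 | tert-butyl{[(2S)-6-geranyl-5,7-bis(methoxymethoxy)-2-(3-methoxy-4,5-bis(methoxymethoxy)phenyl)-2H-chromen-4-yl]oxy}dimethylsilane | COc1cc([C@@H]2C=C(O[Si](C)(C)C(C)(C)C)c3c(cc(OCOC)c(C/C=C(\C)CCC=C(C)C)c3OCOC)O2)cc(OCOC)c1OCOC | intermediate (product of the key step)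
20 | (2S)-6-geranyl-5,7-bis(methoxymethoxy)-2-[3-methoxy-4,5-bis(methoxymethoxy)phenyl]chroman-4-one | COc1cc([C@@H]2CC(=O)c3c(cc(OCOC)c(C/C=C(\C)CCC=C(C)C)c3OCOC)O2)cc(OCOC)c1OCOC | intermediate (not isolated)
21 | (2S)-2-(3,4-dihydroxy-5-methoxyphenyl)-6-[(2E)-3,7-dimethylocta-2,6-dienyl]-5,7-dihydroxychroman-4-one | COc1cc([C@@H]2CC(=O)c3c(cc(O)c(C/C=C(\C)CCC=C(C)C)c3O)O2)cc(O)c1O | target

## Step count and least certain steps

Total: 15 steps. Longest linear sequence: 11 steps (steps 1–7 and 12–15 from phloroglucinol); the ring-B branch (steps 8–11) joins at step 12.

**Step 14 (key step).** The closure has to take place on a hindered, electron-rich 1,1-disubstituted enol silane flanked by two ortho substituents, and the product carries a peri interaction between the C4 siloxy and C5 MOM-oxy groups. If cyclisation is slow, catalyst decomposition to ruthenium hydrides can migrate the allylic double bond and destroy C2, the vinyl group can dimerise, and heating to force conversion invites electrocyclic opening of the 2H-chromene with loss of configuration. A first response within the step would be the molybdenum alkylidene Mo(=CHCMe2Ph)(=N-2,6-i-Pr2C6H3)[OC(CF3)2Me]2, which is more tolerant of enol ethers. The fallback abandons the metathesis and sets out from **10** and **12**. Claisen–Schmidt condensation (KOH, EtOH) would give the 2′-hydroxychalcone F1, whose only free hydroxyl is the one that must become O1. An enantioselective intramolecular oxa-Michael addition under a bifunctional cinchona-derived thiourea would close ring C and return to the route at **20**, which would be isolated and deprotected as in step 15. The enantiomeric purity from this reversible closure would probably be lower and might have to be raised by crystallisation or chromatography on a chiral phase.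

**Step 12.** The phenoxide of **10** is hydrogen-bonded to the ketone and ortho-substituted, so attack on the allyl complex may be slow. Because the aryloxide is a fair leaving group, the branched ether may re-ionise on the catalyst, with erosion of the branched selectivity and of the enantiomeric purity. The fallback sets the stereocentre separately and sets out from **12**. Enantioselective vinylation with Zn(CH=CH2)2 and a chiral amino alcohol would give the (1S)-allylic alcohol F2, which would be converted (n-BuLi, Boc2O) into the branched tert-butyl carbonate F3. The branched-selective and stereoretentive allylic etherification of **10** catalysed by [Cp*Ru(MeCN)3]PF6 would return to the route at **16**.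

**Step 7 (with the carbinol from step 6).** The ortho-hydroxybenzylic alcohol **9** on a trioxygenated ring can lose water through an ortho-quinone methide, and the free electron-rich phenol can be over-oxidised during the MnO2 step. The fallback moves both operations behind the etherification and sets out from **8**. Coupling **8** with **15** under the conditions of step 12 would give the aldehyde ether F4. MeMgBr would give the carbinol F5 as a mixture of epimers, and Dess–Martin periodinane (buffered with NaHCO3) would return to the route at **16**, bypassing **9** and **10**.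

**Step 15.** Under protic acid the geranyl chain can cyclise onto the freed C5 or C7 hydroxyl or add the solvent, and prolonged warming can open ring C through the para-hydroxybenzylic C2–O bond. The fallback separates the two events and avoids protic acid in the second. Setting out from **19**, buffered fluoride (HF·pyridine with excess pyridine, THF, 0 °C) would release the ketone **20**, which would be isolated. The acetals would then be removed with ZnBr2 and 1-propanethiol in CH2Cl2 at 0 °C, arriving at **21**. No new compound is involved.

## Further compounds

F1 | step 14 | (2E)-1-[3-geranyl-6-hydroxy-2,4-bis(methoxymethoxy)phenyl]-3-[3-methoxy-4,5-bis(methoxymethoxy)phenyl]prop-2-en-1-one | COCOc1cc(O)c(C(=O)/C=C/c2cc(OC)c(OCOC)c(OCOC)c2)c(OCOC)c1C/C=C(\C)CCC=C(C)C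
F2 | step 12 | (1S)-1-[3-methoxy-4,5-bis(methoxymethoxy)phenyl]prop-2-en-1-ol | C=C[C@H](O)c1cc(OC)c(OCOC)c(OCOC)c1
F3 | step 12 | tert-butyl (1S)-1-[3-methoxy-4,5-bis(methoxymethoxy)phenyl]prop-2-enyl carbonate | C=C[C@H](OC(=O)OC(C)(C)C)c1cc(OC)c(OCOC)c(OCOC)c1
F4 | step 7 | 3-geranyl-2,4-bis(methoxymethoxy)-6-[(1S)-1-(3-methoxy-4,5-bis(methoxymethoxy)phenyl)prop-2-enyloxy]benzaldehyde | C=C[C@H](Oc1cc(OCOC)c(C/C=C(\C)CCC=C(C)C)c(OCOC)c1C=O)c1cc(OC)c(OCOC)c(OCOC)c1
F5 | step 7 | 1-{3-geranyl-2,4-bis(methoxymethoxy)-6-[(1S)-1-(3-methoxy-4,5-bis(methoxymethoxy)phenyl)prop-2-enyloxy]phenyl}ethanol, mixture of carbinol epimers | C=C[C@H](Oc1cc(OCOC)c(C/C=C(\C)CCC=C(C)C)c(OCOC)c1C(C)O)c1cc(OC)c(OCOC)c(OCOC)c1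
F0 | step 15 | none | none
A1 | alternative 1 | (2S)-6-geranyl-5-hydroxy-2-[3-methoxy-4,5-bis(methoxymethoxy)phenyl]-7-(triisopropylsilyloxy)chroman-4-one | COc1cc([C@@H]2CC(=O)c3c(cc(O[Si](C(C)C)(C(C)C)C(C)C)c(C/C=C(\C)CCC=C(C)C)c3O)O2)cc(OCOC)c1OCOC
A2 | alternative 1 | (2S)-6-(diazoacetyl)-2-[3-methoxy-4,5-bis(methoxymethoxy)phenyl]-2,3-dihydro-4H-pyran-4-one | COc1cc([C@@H]2CC(=O)C=C(C(=O)C=[N+]=[N-])O2)cc(OCOC)c1OCOC
A3 | alternative 1 | [(4E)-5,9-dimethyldeca-4,8-dien-1-ynyloxy]triisopropylsilane | CC(C)=CCC/C(C)=C/CC#CO[Si](C(C)C)(C(C)C)C(C)C
A4 | alternative 2 | (2S)-5,7-bis(tert-butyldimethylsilyloxy)-2-[3,4-bis(tert-butyldimethylsilyloxy)-5-methoxyphenyl]-6-geranylchroman-4-one | COc1cc([C@@H]2CC(=O)c3c(cc(O[Si](C)(C)C(C)(C)C)c(C/C=C(\C)CCC=C(C)C)c3O[Si](C)(C)C(C)(C)C)O2)cc(O[Si](C)(C)C(C)(C)C)c1O[Si](C)(C)C(C)(C)C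
A5 | alternative 2 | 2-diazo-1-{2-[3,4-bis(tert-butyldimethylsilyloxy)-5-methoxybenzyloxy]-4,6-bis(tert-butyldimethylsilyloxy)-5-geranylphenyl}ethanone | [N-]=[N+]=CC(=O)c1c(OCc2cc(OC)c(O[Si](C)(C)C(C)(C)C)c(O[Si](C)(C)C(C)(C)C)c2)cc(O[Si](C)(C)C(C)(C)C)c(C/C=C(\C)CCC=C(C)C)c1O[Si](C)(C)C(C)(C)C
A6 | alternative 3 | (2S,4S)-6-geranyl-5,7-bis(methoxymethoxy)-2-[3-methoxy-4,5-bis(methoxymethoxy)phenyl]chroman-4-ol | COc1cc([C@@H]2C[C@H](O)c3c(cc(OCOC)c(C/C=C(\C)CCC=C(C)C)c3OCOC)O2)cc(OCOC)c1OCOC
A7 | alternative 3 | (1S,3S)-1-[2-bromo-5-geranyl-4,6-bis(methoxymethoxy)phenyl]-3-[3-methoxy-4,5-bis(methoxymethoxy)phenyl]propane-1,3-diol | COc1cc([C@@H](O)C[C@H](O)c2c(Br)cc(OCOC)c(C/C=C(\C)CCC=C(C)C)c2OCOC)cc(OCOC)c1OCOC
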